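The runs were generated by integration on assumed constants; noise was put on by code.

4 questions stand on these flasks: which one holds the most target, and how much target each holds at its end.

- the flask with the highest amount of target, in percent of the starting material charged ("all alike" if they lie within 1.5 percentage points) (gamma / epsilon / eta / all alike)
- final target, as a percentage of the starting material charged, in gamma
- final target, as a percentage of the starting material charged, in epsilon
- final target, as a percentage of the starting material charged, in eta

| flask | starting material | protic impurity | free catalyst | stray impurity | temperature | remark | time |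
|---|---|---|---|---|---|---|---|
| dawn | 29 mM | 8.8 mM | 4.4 mM | 1.3 mM | 78 °C | run made earlier |  |
| noon | 66 mM | 8.8 mM | 4.4 mM | 1.3 mM | 94 °C | run made earlier |  |
| dusk | 44 mM | 8.8 mM | 6.6 mM | 1.3 mM | 78 °C | run made earlier |  |
| gamma | 44 mM | 8.80 mM | 4.4 mM | 1.3 mM | 100 °C |  | 12 h |
| epsilon | 44 mM | 8.80 mM | 4.4 mM | 1.3 mM | 70 °C |  | 12 h |
| eta | 44 mM | 8.80 mM | 4.4 mM | 1.3 mM | 85 °C |  | 12 h |

- dawn (time / h: target / %, starting material / %): 4.00: 0.2, 95.9; 8.00: 0.8, 92.8; 15.0: 1.5, 89.9; 20.0: 2.1, 87.7; 25.0: 2.9, 86.3; 30.0: 4.4, 84.6
- noon (time / h: target / %, starting material / %): 0.833: 0.1, 97.1; 1.33: 0.4, 96.0; 2.00: 0.8, 95.2; 4.00: 1.5, 92.6; 6.00: 2.8, 90.4; 10.0: 4.8, 86.7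
- dusk (time / h: target / %, starting material / %): 2.50: 0.1, 96.1; 8.00: 0.6, 90.8; 12.0: 2.0, 88.0; 20.0: 3.0, 84.9; 30.0: 5.3, 81.4

(standard deviation of a reading: 0.3 percentage points)

- the numbers in the tables scatter with a standard deviation of 0.3 percentage points

1. The quantity to carry is the working catalyst, [free catalyst] minus [stray impurity] as charged, 3.10 mM in gamma, eta and epsilon. This takes one stray impurity to remove one free catalyst, an assumption that the readings can test in two separate ways.

2. First way: the gap, meaning starting material found neither as starting material nor as target. In dawn it reads 3.13 mM at 25.0 h and 3.19 mM at 30.0 h, a step of 0.2 points of the charge against a scatter of 0.3 points on each reading, so these two readings do not show whether the gap has levelled off. The last reading lies near the working catalyst of dawn, 3.10 mM, and below the charge of 4.4 mM.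

3. Second way: target in mM divided by catalyst gives turnovers. At 30.0 h, dawn gives 0.412 per working catalyst and dusk gives 0.440. Per charged catalyst they give 0.290 and 0.353, a wider difference. Dawn and dusk differ in starting material as well as in catalyst, so this comparison leans towards the subtraction and does not prove it.

4. They part in noon. There the gap climbs from 4.49 mM at 6.00 h to 5.61 mM at 10.0 h, past even the catalyst charge. Catalyst cannot hold that much, so the noon gap contains a second, slow loss of starting material. The gap is therefore the way that cheats: the same loss may sit in the dawn gap too, so its nearness to the working catalyst proves nothing, and the turnover count stays.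

5. Turnovers per hour are 0.0137 h⁻¹ in dawn and 0.102 h⁻¹ in noon. Taking the same factor for each equal step of temperature, and multiplying by the working catalyst and 12 h, this reckoning gives gamma 18.3%, eta 2.79% and epsilon 0.425%, so gamma leads.

6. The forecast, built on “a resting complex then slowly releasing target”, names gamma with 11%, which is lower than this reckoning, and gives 2.3% for eta and 0.3% for epsilon.

7. The flasks give gamma 15.0%, the highest, eta 2.61% and epsilon 0.170%.

    starting material + free catalyst → catalyst intermediate A (k = 17.0 L mol⁻¹ h⁻¹, Ea = 82.0 kJ mol⁻¹)
    catalyst intermediate A ⇌ catalyst intermediate B (K = 0.390, k = 1.20 h⁻¹, Ea = 104 kJ mol⁻¹, ΔH = 5.00 kJ mol⁻¹)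
    starting material + protic impurity → quenched substrate (k = 1.10 L mol⁻¹ h⁻¹, Ea = 101 kJ mol⁻¹)
    free catalyst + stray impurity → spent catalyst (k = 1200 L mol⁻¹ h⁻¹, Ea = 49.0 kJ mol⁻¹)
    catalyst intermediate B → free catalyst + target (k = 1.30 h⁻¹, Ea = 121 kJ mol⁻¹)
    (constants at 100 °C)

8. In gamma at 12.0 h, spent catalyst stands at 29.5% of the catalyst charged, which is 1.30 mM, and stray impurity at 0%. A neighbour flask repeats gamma with 3.2 mM of stray impurity, so its working catalyst is 1.20 mM. Scaling the target of gamma by working catalyst gives 5.81%, and that neighbour flask holds 6.82%.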